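**Retr­osynthetic overview** (cembrane numbering: C1 = CH bearing C15–C17, C3 = CHOAc, C4 and C7 = oxolane carbons, C8 = carbinol, C11 = ketone, C12 = lactone-oxygen carbon, C16 = lactone carbonyl)
1. The seven-membered lactone is cut at C16–O(C12); the acrylic acid comes from the C16 methyl group by allylic oxidation after the carbocycle is closed.
2. The 14-membered carbocycle is cut at C8–C9. The plan rests on the γ-hydroxy ketone C8(OH)–C9–C10–C11(=O) in this ring, a homoaldol retron whose carbinol carbon C8 lies next to the oxolane oxygen on C7 (chelation); the ends are a C11 cyclopropanol and a C8 methyl ketone.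
3. The seco chain is cut at C2–C3 (alkyllithium plus aldehyde, then oxidation and reagent-controlled reduction for 3S). The west chloride comes from (R)-carvone (C1, C12; ring cleaved between C11 and C2; cyclopropanol by Kulinkovich reaction); the east oxolane aldehyde comes from (R)-linalool (C4; C7 by reagent-controlled epoxidation and cyclisation).
4. Ring order: cyclopropane (step 8, spent in step 21) and oxolane (step 10) on separate branches, then the 14-membered carbocycle (step 21), then the seven-membered lactone (step 26).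
5. Protection: C12–OTBS to the end; the cyclopropanol as TES ether and the C8 ketone as dimethyl ketal until one acid step frees both.

Key step: step 21

Assumption: the L-configured (mirror-image) Shi ketone is taken as accessible from L-sorbose by the standard preparation. C16 is carried as a methyl group through the ring closure and oxidised afterwards; this changes no bond made in the key step.

**Route**

Step 1
Reactants: 1 (R)-carvone
Product: 2 (1R,4R,6R)-1-methyl-4-(prop-1-en-2-yl)-7-oxabicyclo[4.1.0]heptan-2-one (oxirane trans to isopropenyl)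
Conditions: 30% H2O2, NaOH (aq), MeOH, 0 °C
Reagents that add atoms: hydrogen peroxide (OO)
Why: Weitz–Scheffer nucleophilic epoxidation; hydroperoxide adds axially to the β-carbon anti to the isopropenyl group, so the oxirane oxygen ends trans to it, which is the C12–O configuration of the target.

Step 2
Reactants: 2 trans-carvone epoxide
Product: 3 (1R,4R)-1-methyl-4-(prop-1-en-2-yl)cyclohexane-1,2-diol (both C2 epimers)
Conditions: LiAlH4, THF, 0 °C → reflux
Reagents that add atoms: none
Why: Hydride reduction of the ketone and SN2 opening of the oxirane at its secondary carbon should leave the tertiary C–O bond and its configuration untouched; the secondary carbinol is oxidised in step 3, so its configuration does not matter.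

Step 3
Reactants: 3 diol
Product: 4 (2R,5R)-2-hydroxy-2-methyl-5-(prop-1-en-2-yl)cyclohexan-1-one
Conditions: 2-iodoxybenzoic acid (IBX), DMSO, rt
Reagents that add atoms: none
Why: IBX oxidation of the secondary alcohol of a 1,2-diol stops at the α-ketol without C–C cleavage and does not touch the tertiary alcohol or the alkene.

Step 4
Reactants: 4 α-ketol
Product: 5 (2R,5R)-2-[(tert-butyldimethylsilyl)oxy]-2-methyl-5-(prop-1-en-2-yl)cyclohexan-1-one
Conditions: TBSOTf, 2,6-lutidine, CH2Cl2, −78 → 0 °C
Reagents that add atoms: tert-butyldimethylsilyl trifluoromethanesulfonate (CC(C)(C)[Si](C)(C)OS(=O)(=O)C(F)(F)F)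
Why: Silyl triflate silylation of a tertiary alcohol; the ether blocks ketol cleavage on this side in step 6 and serves as the C12 ether in the key step.

Step 5
Reactants: 5 silyl ether
Product: 7 (2R,5S)-2-[(tert-butyldimethylsilyl)oxy]-6-hydroxy-2-methyl-5-(prop-1-en-2-yl)cyclohexan-1-one (both C6 epimers), via potassium enolate 6 (not isolated)
Conditions: KN(SiMe3)2, THF, −78 °C; then 3-phenyl-2-(phenylsulfonyl)oxaziridine, −78 °C
Reagents that add atoms: 3-phenyl-2-(phenylsulfonyl)oxaziridine (O=S(=O)(N1OC1c1ccccc1)c1ccccc1)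
Why: Davis α-hydroxylation of the only enolate that can form (the other α-carbon is quaternary); the new carbinol carbon is cleaved in step 6, so its configuration is irrelevant.

Step 6
Reactants: 7 α'-hydroxy ketone
Product: 9 methyl (2R,5S)-2-[(tert-butyldimethylsilyl)oxy]-5-(hydroxymethyl)-2,6-dimethylhept-6-enoate, via aldehyde ester 8 (not isolated)
Conditions: Pb(OAc)4, MeOH–PhH (1:1), 0 °C; Celite filtration; then NaBH4, MeOH, −20 °C
Reagents that add atoms: methanol (CO)
Why: Criegee-type α-ketol cleavage in methanol breaks the C11–C2 ring bond to the methyl ester and the aldehyde 8, which is reduced at once so that its allylic α-stereocentre (C1) cannot epimerise or move into conjugation; the hindered ester is not reduced.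

Step 7
Reactants: 9 hydroxy ester
Product: 10 methyl (2R,5S)-2-[(tert-butyldimethylsilyl)oxy]-5-(chloromethyl)-2,6-dimethylhept-6-enoate
Conditions: PPh3, N-chlorosuccinimide, THF, 0 °C → rt
Reagents that add atoms: N-chlorosuccinimide (O=C1CCC(=O)N1Cl)
Why: Appel-type chlorination of the primary alcohol through the alkoxyphosphonium salt; a primary chloride tolerates the Grignard and titanium reagents of step 8.

Step 8
Reactants: 10 chloro ester; 11 ethylmagnesium bromide
Product: 12 1-[(2R,5S)-2-[(tert-butyldimethylsilyl)oxy]-5-(chloromethyl)-6-methylhept-6-en-2-yl]cyclopropan-1-ol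
Conditions: EtMgBr (3 equiv, slow addition), Ti(OiPr)4 (0.5 equiv), THF, 0 °C → rt
Reagents that add atoms: ethylmagnesium bromide 11 (CC[Mg]Br)
Why: Kulinkovich cyclopropanation; the titanacyclopropane from two ethyl groups inserts the ester carbonyl and closes to the cyclopropanol (C9, C10 from the Grignard reagent), while the 1,1-disubstituted alkene and the alkyl chloride are spectators.

Step 9
Reactants: 12 cyclopropanol
Product: 13 west chloride, the triethylsilyl ether of 12
Conditions: TESOTf, 2,6-lutidine, CH2Cl2, −78 °C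
Reagents that add atoms: triethylsilyl trifluoromethanesulfonate (CC[Si](CC)(CC)OS(=O)(=O)C(F)(F)F)
Why: Silylation masks the cyclopropanol against the alkyllithium, the oxidation and the acetylation that follow; TES is cleaved later by mild acid that spares the tertiary TBS ether.

Step 10
Reactants: 14 (R)-linalool
Product: 16 2-[(2R,5R)-5-ethenyl-5-methyloxolan-2-yl]propan-2-ol (trans-furanoid linalool oxide), via (6S)-6,7-epoxylinalool 15 (not isolated)
Conditions: L-configured Shi ketone (0.3 equiv), KHSO5 (as 2KHSO5·KHSO4·K2SO4), K2CO3, n-Bu4NHSO4, MeCN–CH2(OMe)2–aq. Na2B4O7 buffer, 0 °C; then camphorsulfonic acid (cat.), CH2Cl2, 0 °C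
Reagents that add atoms: potassium peroxymonosulfate ([K+].OOS(=O)(=O)[O-])
Why: Shi asymmetric epoxidation; the dioxirane attacks only the trisubstituted alkene, under reagent control, to give the (6S)-oxirane, and acid-catalysed 5-exo opening by the tertiary hydroxyl with inversion should give the 2,5-trans oxolane (C7 = R), the minor pyranoid isomer being removed.

Step 11
Reactants: 16 trans-linalool oxide
Product: 17 (2R,5R)-2-ethenyl-2-methyl-5-(prop-1-en-2-yl)oxolane
Conditions: POCl3, pyridine, 0 °C → rt
Reagents that add atoms: none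
Why: E2 dehydration through the dichlorophosphate; the six methyl hydrogens are more accessible than the single ring C7–H, so the isopropenyl isomer should dominate, and any enol ether isomer is lost on aqueous work-up.

Step 12
Reactants: 17 diene
Product: 18 (2R,5R)-2-ethenyl-2-methyl-5-(2-methyloxiran-2-yl)oxolane (both oxirane epimers)
Conditions: mCPBA (1.05 equiv), NaHCO3, CH2Cl2, 0 °C
Reagents that add atoms: 3-chloroperoxybenzoic acid (OOC(=O)c1cccc(Cl)c1)
Why: Prilezhaev epoxidation is far faster at the 1,1-disubstituted alkene than at the monosubstituted vinyl group on the quaternary carbon, so one equivalent should differentiate them.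

Step 13
Reactants: 18 epoxide
Product: 19 1-[(2R,5R)-5-ethenyl-5-methyloxolan-2-yl]ethan-1-one
Conditions: H5IO6, THF–H2O, 0 °C → rt
Reagents that add atoms: water (O)
Why: Periodic acid opens the oxirane to the diol and cleaves it (Malaprade cleavage) to the methyl ketone and formaldehyde, excising the surplus methyl-derived carbon without touching the vinyl group.

Step 14
Reactants: 19 methyl ketone
Product: 20 (2R,5R)-5-(1,1-dimethoxyethyl)-2-ethenyl-2-methyloxolane
Conditions: HC(OMe)3, MeOH, pyridinium p-toluenesulfonate (cat.), rt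
Reagents that add atoms: trimethyl orthoformate (COC(OC)OC); methanol (CO)
Why: Acid-catalysed ketalisation with orthoformate as water scavenger masks the C8 ketone as a dimethyl ketal, stable to the organolithium, the oxidation and the borane of steps 16–18; brief mild acid limits enolisation at C7.

Step 15
Reactants: 20 ketal
Product: 21 east aldehyde, (2R,5R)-5-(1,1-dimethoxyethyl)-2-methyloxolane-2-carbaldehyde
Conditions: O3, pyridine (3 equiv), CH2Cl2, −78 °C
Reagents that add atoms: ozone ([O-][O+]=O)
Why: Ozonolysis in the presence of pyridine cleaves the vinyl group directly to the aldehyde under non-acidic conditions that keep the ketal; the aldehyde has no α-hydrogen.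

Step 16
Reactants: 13 west chloride; 21 east aldehyde
Product: 23 seco C3 carbinol (both C3 epimers; C12–OTBS, cyclopropyl–OTES, C8 dimethyl ketal), via alkyllithium 22 (not isolated)
Conditions: Li, 4,4'-di-tert-butylbiphenyl, THF, −78 °C (titrated to persistent green); then 21, −78 °C
Reagents that add atoms: none
Why: Reductive lithiation of the primary chloride by the arene radical anion gives the C2 alkyllithium, which adds 1,2 to the non-enolisable aldehyde to form C2–C3; the C3 configuration is not controlled here and is reset in steps 17 and 18.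

Step 17
Reactants: 23 C3 carbinol
Product: 24 seco C3 ketone
Conditions: Dess–Martin periodinane, NaHCO3, CH2Cl2, rt
Reagents that add atoms: none
Why: Buffered Dess–Martin oxidation merges both C3 epimers into one ketone and spares the silyl ethers, the ketal and the alkene.

Step 18
Reactants: 24 C3 ketone
Product: 25 seco (3S)-carbinol
Conditions: (R)-2-methyl-CBS-oxazaborolidine (0.5 equiv), catecholborane, toluene, −78 → −20 °C
Reagents that add atoms: none
Why: Corey–Bakshi–Shibata reduction; with the quaternary C4 as the large and C2H2 as the small substituent the (R)-oxazaborolidine should deliver hydride to the face that gives 3S, overriding the weak bias of C4 (its methyl and ring CH2 are similar in size), and catecholborane leaves the alkene alone.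

Step 19
Reactants: 25 (3S)-carbinol
Product: 26 seco (3S)-acetate
Conditions: Ac2O, DMAP, Et3N, CH2Cl2, rt
Reagents that add atoms: acetic anhydride (CC(=O)OC(C)=O)
Why: DMAP-catalysed acetylation of the only free hydroxyl installs the C3 acetate of the target.

Step 20
Reactants: 26 acetate
Product: 27 seco cyclopropanol methyl ketone (C11 cyclopropanol, C8 methyl ketone, C12–OTBS, C3–OAc)
Conditions: pyridinium p-toluenesulfonate, acetone–H2O (10:1), rt → 40 °C
Reagents that add atoms: water (O)
Why: Mild Brønsted-acid hydrolysis removes the dimethyl ketal and the triethylsilyl ether in one operation while the hindered tertiary TBS ether and the acetate survive; the C12 silyl ether prevents ionisation next to the cyclopropanol.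

Step 21
Reactants: 27 seco cyclopropanol methyl ketone
Product: 30 macrocyclic γ-hydroxy ketone (1R,3S,4R,7R,8R,12R; 14-membered ring with oxolane bridge; C12–OTBS), via ethylzinc cyclopropoxide 28 (not isolated), via zinc homoenolate 29 (not isolated)
Conditions: Et2Zn (2 equiv), CH2Cl2, 0 °C; then MgBr2·OEt2 (3 equiv), 2 mM, 0 °C → rt; aq. NH4Cl
Reagents that add atoms: none
Why: Proposed new method: Et2Zn deprotonates the cyclopropanol to the ethylzinc cyclopropoxide 28, which opens reversibly at one of its two equivalent C11–CH2 bonds, with release of ring strain, to the β-zincio ketone 29, and the C9–Zn bond then adds irreversibly to the C8 ketone held in a five-membered MgBr2 chelate with the oxolane oxygen on C7, which drains the equilibrium. The closest known reaction type is the intermolecular carbonyl addition of zinc and titanium homoenolates made from cyclopropanols or siloxycyclopropanes, here run within one molecule with chelate activation in place of silyl chloride activation. The 14-membered carbocycle closes by attack on the exocyclic C8=O (14-exo-trig) at high dilution. C8 is set by Cram-chelate control: with the carbonyl oxygen and the ring oxygen syn on magnesium, C9 enters from the side of the C7 hydrogen, away from C6, which gives 8R. The step needs a single homoenolate, which the quaternary C12 and the equivalence of the two ring methylenes guarantee, and attack on the ketone rather than on the C3 acetate, which the chelate activation secures; the silyl ether on C12 excludes ketol or acyl shifts at the new C11 ketone.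

Step 22
Reactants: 30 macrocycle
Product: 31 C16 allylic alcohol of 30
Conditions: SeO2 (0.5 equiv), t-BuOOH, CH2Cl2, rt
Reagents that add atoms: tert-butyl hydroperoxide (CC(C)(C)OO); selenium dioxide (O=[Se]=O)
Why: Allylic oxidation with SeO2 and t-BuOOH (ene reaction at the terminal CH2, then [2,3]-sigmatropic shift) should oxidise the methyl group of the isopropenyl unit rather than the hindered C1–H; any enal formed converges in step 23.

Step 23
Reactants: 31 allylic alcohol
Product: 32 C16 enal
Conditions: MnO2, CH2Cl2, rt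
Reagents that add atoms: none
Why: MnO2 oxidises only the primary allylic alcohol; the tertiary alcohol, ketone and acetate are inert.

Step 24
Reactants: 32 enal
Product: 33 C16 acrylic acid (C12–OTBS)
Conditions: NaClO2, NaH2PO4, 2-methylbut-2-ene, t-BuOH–H2O, 0 °C → rt
Reagents that add atoms: sodium chlorite ([Na+].[O-]Cl=O)
Why: Pinnick oxidation converts the enal to the acid without touching the alkene, the scavenger removing hypochlorous acid.

Step 25
Reactants: 33 acid
Product: 34 seco hydroxy acid (C12–OH free)
Conditions: HF (48% aq), MeCN, rt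
Reagents that add atoms: none
Why: Fluoride-assisted cleavage of the tertiary TBS ether; acetate, ketone, oxolane and acrylic acid are stable to aqueous HF in MeCN.

Step 26
Reactants: 34 hydroxy acid
Product: 36 target CNP0198878.1, via mixed anhydride 35 (not isolated)
Conditions: 2,4,6-trichlorobenzoyl chloride, Et3N, THF, rt; then DMAP, toluene, 60 °C
Reagents that add atoms: none
Why: Yamaguchi lactonisation; DMAP converts the mixed anhydride 35 into an acylpyridinium that the C12 hydroxyl captures in a seven-membered closure, kinetically preferred over the ten-membered or larger rings available through the C8 hydroxyl.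

**Compound list**

1 | (R)-(−)-carvone | CC1=CC[C@H](CC1=O)C(C)=C | starting material
2 | (1R,4R,6R)-1-methyl-4-(prop-1-en-2-yl)-7-oxabicyclo[4.1.0]heptan-2-one | CC(=C)[C@@H]1C[C@H]2O[C@@]2(C)C(=O)C1 | intermediate
3 | (1R,4R)-1-methyl-4-(prop-1-en-2-yl)cyclohexane-1,2-diol, C2 epimers | CC(=C)[C@@H]1CC[C@](O)(C)C(O)C1 | intermediate
4 | (2R,5R)-2-hydroxy-2-methyl-5-(prop-1-en-2-yl)cyclohexan-1-one | CC(=C)[C@@H]1CC[C@](O)(C)C(=O)C1 | intermediate
5 | (2R,5R)-2-[(tert-butyldimethylsilyl)oxy]-2-methyl-5-(prop-1-en-2-yl)cyclohexan-1-one | CC(=C)[C@@H]1CC[C@](O[Si](C)(C)C(C)(C)C)(C)C(=O)C1 | intermediate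
6 | potassium enolate of 5 | CC(=C)[C@@H]1CC[C@](O[Si](C)(C)C(C)(C)C)(C)C(O[K])=C1 | intermediate
7 | (2R,5S)-2-[(tert-butyldimethylsilyl)oxy]-6-hydroxy-2-methyl-5-(prop-1-en-2-yl)cyclohexan-1-one, C6 epimers | CC(=C)[C@@H]1CC[C@](O[Si](C)(C)C(C)(C)C)(C)C(=O)C1O | intermediate
8 | methyl (2R,5S)-2-[(tert-butyldimethylsilyl)oxy]-5-formyl-2,6-dimethylhept-6-enoate | COC(=O)[C@](C)(O[Si](C)(C)C(C)(C)C)CC[C@H](C=O)C(C)=C | intermediate
9 | methyl (2R,5S)-2-[(tert-butyldimethylsilyl)oxy]-5-(hydroxymethyl)-2,6-dimethylhept-6-enoate | COC(=O)[C@](C)(O[Si](C)(C)C(C)(C)C)CC[C@H](CO)C(C)=C | intermediate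
10 | methyl (2R,5S)-2-[(tert-butyldimethylsilyl)oxy]-5-(chloromethyl)-2,6-dimethylhept-6-enoate | COC(=O)[C@](C)(O[Si](C)(C)C(C)(C)C)CC[C@H](CCl)C(C)=C | intermediate
11 | ethylmagnesium bromide | CC[Mg]Br | starting material
12 | 1-[(2R,5S)-2-[(tert-butyldimethylsilyl)oxy]-5-(chloromethyl)-6-methylhept-6-en-2-yl]cyclopropan-1-ol | OC1(CC1)[C@](C)(O[Si](C)(C)C(C)(C)C)CC[C@H](CCl)C(C)=C | intermediate
13 | west chloride: triethylsilyl ether of 12 | CC[Si](CC)(CC)OC1(CC1)[C@](C)(O[Si](C)(C)C(C)(C)C)CC[C@H](CCl)C(C)=C | intermediate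
14 | (R)-(−)-linalool | C=C[C@](C)(O)CCC=C(C)C | starting material
15 | (3R)-5-[(2S)-3,3-dimethyloxiran-2-yl]-3-methylpent-1-en-3-ol | C=C[C@](C)(O)CC[C@@H]1OC1(C)C | intermediate
16 | 2-[(2R,5R)-5-ethenyl-5-methyloxolan-2-yl]propan-2-ol | C=C[C@@]1(C)CC[C@@H](O1)C(C)(C)O | intermediate
17 | (2R,5R)-2-ethenyl-2-methyl-5-(prop-1-en-2-yl)oxolane | C=C[C@@]1(C)CC[C@@H](O1)C(C)=C | intermediate
18 | (2R,5R)-2-ethenyl-2-methyl-5-(2-methyloxiran-2-yl)oxolane, oxirane epimers | C=C[C@@]1(C)CC[C@@H](O1)C2(C)CO2 | intermediate
19 | 1-[(2R,5R)-5-ethenyl-5-methyloxolan-2-yl]ethan-1-one | C=C[C@@]1(C)CC[C@@H](O1)C(C)=O | intermediate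
20 | (2R,5R)-5-(1,1-dimethoxyethyl)-2-ethenyl-2-methyloxolane | C=C[C@@]1(C)CC[C@@H](O1)C(C)(OC)OC | intermediate
21 | east aldehyde: (2R,5R)-5-(1,1-dimethoxyethyl)-2-methyloxolane-2-carbaldehyde | O=C[C@@]1(C)CC[C@@H](O1)C(C)(OC)OC | intermediate
22 | C2 alkyllithium from 13 | [Li]C[C@@H](CC[C@@](C)(O[Si](C)(C)C(C)(C)C)C1(CC1)O[Si](CC)(CC)CC)C(C)=C | intermediate
23 | seco C3 carbinol (1R,4R,7R,12R; C3 epimers; C12–OTBS, cyclopropyl–OTES, C8 dimethyl ketal) | C=C(C)[C@H](CC[C@@](C)(O[Si](C)(C)C(C)(C)C)C1(CC1)O[Si](CC)(CC)CC)CC(O)[C@@]1(C)CC[C@@H](O1)C(C)(OC)OC | intermediate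
24 | seco C3 ketone (1R,4R,7R,12R) | C=C(C)[C@H](CC[C@@](C)(O[Si](C)(C)C(C)(C)C)C1(CC1)O[Si](CC)(CC)CC)CC(=O)[C@@]1(C)CC[C@@H](O1)C(C)(OC)OC | intermediate
25 | seco (3S)-carbinol (1R,3S,4R,7R,12R) | C=C(C)[C@H](CC[C@@](C)(O[Si](C)(C)C(C)(C)C)C1(CC1)O[Si](CC)(CC)CC)C[C@H](O)[C@@]1(C)CC[C@@H](O1)C(C)(OC)OC | intermediate
26 | seco (3S)-acetate (1R,3S,4R,7R,12R) | C=C(C)[C@H](CC[C@@](C)(O[Si](C)(C)C(C)(C)C)C1(CC1)O[Si](CC)(CC)CC)C[C@H](OC(C)=O)[C@@]1(C)CC[C@@H](O1)C(C)(OC)OC | intermediate
27 | seco cyclopropanol methyl ketone (1R,3S,4R,7R,12R; C12–OTBS, C3–OAc) | C=C(C)[C@H](CC[C@@](C)(O[Si](C)(C)C(C)(C)C)C1(O)CC1)C[C@H](OC(C)=O)[C@@]1(C)CC[C@@H](O1)C(C)=O | intermediate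
28 | ethylzinc cyclopropoxide of 27 | C=C(C)[C@H](CC[C@@](C)(O[Si](C)(C)C(C)(C)C)C1(O[Zn]CC)CC1)C[C@H](OC(C)=O)[C@@]1(C)CC[C@@H](O1)C(C)=O | intermediate
29 | zinc homoenolate (C9–Zn, C11 ketone) | C=C(C)[C@H](CC[C@@](C)(O[Si](C)(C)C(C)(C)C)C(=O)CC[Zn]CC)C[C@H](OC(C)=O)[C@@]1(C)CC[C@@H](O1)C(C)=O | intermediate
30 | macrocyclic γ-hydroxy ketone (1R,3S,4R,7R,8R,12R; C12–OTBS) | C=C(C)[C@H]1C[C@H](OC(C)=O)[C@@]2(C)CC[C@@H](O2)[C@](C)(O)CCC(=O)[C@](C)(O[Si](C)(C)C(C)(C)C)CC1 | intermediate
31 | C16 allylic alcohol of 30 | C=C(CO)[C@H]1C[C@H](OC(C)=O)[C@@]2(C)CC[C@@H](O2)[C@](C)(O)CCC(=O)[C@](C)(O[Si](C)(C)C(C)(C)C)CC1 | intermediate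
32 | C16 enal | C=C(C=O)[C@H]1C[C@H](OC(C)=O)[C@@]2(C)CC[C@@H](O2)[C@](C)(O)CCC(=O)[C@](C)(O[Si](C)(C)C(C)(C)C)CC1 | intermediate
33 | C16 acrylic acid (C12–OTBS) | C=C(C(=O)O)[C@H]1C[C@H](OC(C)=O)[C@@]2(C)CC[C@@H](O2)[C@](C)(O)CCC(=O)[C@](C)(O[Si](C)(C)C(C)(C)C)CC1 | intermediate
34 | hydroxy acid (C12–OH free) | C=C(C(=O)O)[C@H]1C[C@H](OC(C)=O)[C@@]2(C)CC[C@@H](O2)[C@](C)(O)CCC(=O)[C@](C)(O)CC1 | intermediate
35 | mixed anhydride of 34 with 2,4,6-trichlorobenzoic acid | C=C(C(=O)OC(=O)c3c(Cl)cc(Cl)cc3Cl)[C@H]1C[C@H](OC(C)=O)[C@@]2(C)CC[C@@H](O2)[C@](C)(O)CCC(=O)[C@](C)(O)CC1 | intermediate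
36 | CNP0198878.1 (1R,3S,4R,7R,8R,12R) | C=C1C(=O)O[C@]2(C)CC[C@@H]1C[C@H](OC(C)=O)[C@@]1(C)CC[C@@H](O1)[C@](C)(O)CCC2=O | target

**Step count and risks**

Total step count: 26. Longest linear sequence: 20 steps (steps 1–9, then 16–26); the east branch (steps 10–15) has 6 steps.

Steps most likely to fail:

1. Step 21 (homoaldol macrocyclisation). The zinc homoenolate may add too slowly to the chelated ketone, so that it is only protonated on work-up to the ring-opened ethyl ketone; intermolecular addition may outrun the 14-membered closure; and incomplete chelation would erode facial selectivity at C8. The fallback uses known chemistry, sets out from 27 and returns at 30. Vinylmagnesium bromide with MgBr2·OEt2 at −78 °C (chelation-controlled Grignard addition, the cyclopropanol carried as its magnesium alkoxide) should give the tertiary allylic alcohol F1. Aerobic ring opening of the cyclopropanol with catalytic Pd(OAc)2 (pyridine, O2, toluene, 80 °C) should give the vinyl ketone F2. Ring-closing metathesis with the second-generation Grubbs catalyst at high dilution joins C9 and C10 with loss of ethene to the macrocyclic E-enone F3; the 1,1-disubstituted C15=C17 alkene is the slowest metathesis partner. Conjugate reduction with [(Ph3P)CuH]6 then gives 30.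

2. Step 26 (lactonisation). Acylation of the hindered tertiary C12 hydroxyl may be slower than oligomerisation, decay of the mixed anhydride or conjugate addition of DMAP to the acrylate. The fallback sets out from 32 and returns at 36 without passing through a carboxylic acid. Aqueous HF in MeCN removes the silyl ether to give the hydroxy enal F4. Carbene-catalysed oxidative lactonisation (1,4-dimethyl-1,2,4-triazolium iodide, DBU, 3,3',5,5'-tetra-tert-butyl-4,4'-diphenoquinone, THF) then turns the aldehyde into an acyl azolium that is captured by the C12 hydroxyl to give 36.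

3. Step 8 (Kulinkovich reaction). Insertion of the hindered α-silyloxy, α-quaternary ester into the titanacyclopropane may be too slow, leaving ester or giving reduction products. The fallback sets out from 10 and returns at 13, building the cyclopropane from a silyl enol ether instead. MeNH(OMe)·HCl with AlMe3 gives the Weinreb amide F5, and MeMgBr gives the methyl ketone F6. LiN(i-Pr)2 and TESCl give the triethylsilyl enol ether F7; only the methyl group can be deprotonated. Furukawa–Simmons–Smith cyclopropanation (Et2Zn, CH2I2, CH2Cl2, 0 °C), far faster at the enol ether than at the 1,1-disubstituted alkene, delivers 13 directly.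

**Further compounds**

F1 | step 21 | C8 vinyl carbinol of 27 (8R, cyclopropanol intact) | C=C(C)[C@H](CC[C@@](C)(O[Si](C)(C)C(C)(C)C)C1(O)CC1)C[C@H](OC(C)=O)[C@@]1(C)CC[C@@H](O1)[C@](C)(O)C=C
F2 | step 21 | C11 vinyl ketone with C8 vinyl carbinol | C=C(C)[C@H](CC[C@@](C)(O[Si](C)(C)C(C)(C)C)C(=O)C=C)C[C@H](OC(C)=O)[C@@]1(C)CC[C@@H](O1)[C@](C)(O)C=C
F3 | step 21 | macrocyclic (9E)-enone | C=C(C)[C@H]1C[C@H](OC(C)=O)[C@@]2(C)CC[C@@H](O2)[C@](C)(O)/C=C/C(=O)[C@](C)(O[Si](C)(C)C(C)(C)C)CC1
F4 | step 26 | hydroxy enal (C12–OH free, C16 aldehyde) | C=C(C=O)[C@H]1C[C@H](OC(C)=O)[C@@]2(C)CC[C@@H](O2)[C@](C)(O)CCC(=O)[C@](C)(O)CC1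
F5 | step 8 | Weinreb amide of 10 | CON(C)C(=O)[C@](C)(O[Si](C)(C)C(C)(C)C)CC[C@H](CCl)C(C)=C
F6 | step 8 | methyl ketone from F5 | CC(=O)[C@](C)(O[Si](C)(C)C(C)(C)C)CC[C@H](CCl)C(C)=C
F7 | step 8 | triethylsilyl enol ether of F6 | C=C(O[Si](CC)(CC)CC)[C@](C)(O[Si](C)(C)C(C)(C)C)CC[C@H](CCl)C(C)=C
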